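The readings are calculated from invented constants; the scatter is artificial.

Follow the Q that is left, not the L that is made, and ask first which number the answer hangs on.

| setting | violet | teal | Wednesday's | Sunday's |
|---|---|---|---|---|
| Q | 0.034 M | 0.17 M | 0.050 M | 0.20 M |
| remark | run made earlier | run made earlier |  |  |
| time |  |  | 30 h | 50 h |

| run | time / h | L / % | Q / % |
|---|---|---|---|
| violet | 2.00 | 20 | 79 |
| violet | 4.00 | 33 | 64 |
| violet | 6.00 | 43 | 54 |
| violet | 8.00 | 47 | 46 |
| violet | 10.0 | 52 | 42 |
| violet | 12.0 | 57 | 35 |
| violet | 15.0 | 57 | 31 |
| teal | 0.833 | 37 | 61 |
| teal | 2.50 | 63 | 35 |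
| teal | 4.00 | 65 | 26 |
| teal | 6.00 | 74 | 19 |
| teal | 10.0 | 73 | 10 |
| teal | 12.0 | 74 | 10 |
| teal | 15.0 | 73 | 10 |

(readings scatter by 1.5 percentage points)
- which one finishes higher in amount of L, in percent of the Q charged ("neither" within 2 percentage points) (Wednesday's / Sunday's / neither)
- amount of L at the end, in percent of the Q charged, Wednesday's
- amount of L at the end, in percent of the Q charged, Sunday's
- a species is counted by the Q in it: one L or G counts as two
- the numbers in the tables scatter with a standard deviation of 1.5 percentage points
- candidate steps: 2 Q -> L; L <-> G

Charges and times are given, so your doubt lies in two things read from the runs. The speed of Q enters through the amount left, and late in a run an error there is a fraction of a small amount. The division of converted Q between L and G multiplies the converted part, so a slip in it reaches L scaled by that part. That division has to be known well, the speed less.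

Now the numbers. For a second-order loss, the fraction left is one over one plus the time counted in half-times. The teal reading at 6.00 h therefore gives 1.41 h for the half-time, the usual first half-life: the time at which the Q left equals the Q lost. The violet reading at 15.0 h gives 6.74 h. Their ratio of 4.78 stands against a ratio of charges of 5.00, so you scale the half-time inversely with the starting [Q]. Wednesday's flask gets 4.79 h and keeps 13.8% of its Q; Sunday's gets 1.20 h and keeps 2.34%.

The last teal reading puts L at 81.1% of the converted Q. My own reckoning with that share gives 69.9% for Wednesday's and 79.2% for Sunday's, but the share was read at 15.0 h, so I doubt it at 50 h. The forecast stands lower , at 68% and 75.5%, and names Sunday's, holding for Sunday's that “L/G is equilibrated”.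

Sunday's finishes higher, with L at 69.5% against 64.8% for Wednesday's, so Sunday's L lies 6 percentage points below the forecast.

2 Q → L (k = 5.90 × 10⁻⁴ M⁻¹ s⁻¹); L ⇌ G (K = 0.420, k = 7.30 × 10⁻⁶ s⁻¹) In Sunday's flask the step between L and G, taken by itself and both ways together, relaxes with a half-life of 7.80 h, shorter than the 50 h the flask stood. Read that flask at 12 h instead: its half-time 1.20 h gives 9.09% of Q left, and the flask held 8.9%. L there was 75.4%, which is 82.8% of the converted Q, against 71.1% at 50 h.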